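**Strategy.** The route rests on disconnecting the C7–C8 bond of the tetrahydrofuran ring O–C7–C8–C8′–C9′ (lignan numbering) back to a C7–O bond. C8–O and C9′–O of a lactone diol are tied to C7 as a six-membered aryl acetal (a 2-aryl-1,3-dioxane). In the key step the silyl ketene acetal of this dioxane-fused γ-lactone undergoes a Lewis-acid-triggered 1,2 shift of the acetal carbon from oxygen to C8. One operation contracts the dioxane to the tetrahydrofuran, forms C7–C8, unveils the tertiary C8 hydroxyl and sets C7 and C8. It exploits that C8 carries an oxygen next to the benzylic ether carbon C7. The precursor comes from dimethyl (S)-malate and silylated vanillin.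

Key step: step 6

Remark on notation: C7 and C7′ are the aryl-bearing carbons, C8 the carbinol carbon, C8′ the ring-fusion CH, C9 and C9′ the OCH2 carbons. Ring B is O–C7–C8–C8′–C9′ and ring A is O–C7′–C8′–C8–C9. Ar = 3-methoxy-4-(triisopropylsilyloxy)phenyl.

Step 1
Reactants: 1 vanillin
Product: 2 3-methoxy-4-(triisopropylsilyloxy)benzaldehyde
Conditions: iPr3SiCl, imidazole, DMF, rt
Reagents that add atoms: triisopropylsilyl chloride, CC(C)[Si](Cl)(C(C)C)C(C)C
Why: Standard phenol silylation; the aryl TIPS ether should survive the amide base, borane, borohydride and silyl triflate used later and comes off with fluoride without touching benzylic ethers.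

Step 2
Reactants: 3 dimethyl (S)-malate; 2 3-methoxy-4-(triisopropylsilyloxy)benzaldehyde
Product: 5 methyl (2S,3S,4S)-2-Ar-4-hydroxy-5-oxooxolane-3-carboxylate (all-trans lactone), via open-chain aldol adduct 4 (not isolated)
Conditions: 3, LiN(iPr)2 (2.2 equiv), THF, −78 → −20 °C; then 2, −78 °C; AcOH; then TsOH·H2O (cat.), CH2Cl2, rt
Reagents that add atoms: none
Why: Fráter–Seebach aldol, in which the chelated dianion of 3 should react anti to the C2 alkoxide (sets C8′) and its chelated Z(O)-enolate should give the syn carbinol through a Zimmerman–Traxler transition state (sets C7′), after which acid closes the C7′ hydroxyl onto the neighbouring ester to the all-trans γ-lactone.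

Step 3
Reactants: 5 methyl (2S,3S,4S)-2-Ar-4-hydroxy-5-oxooxolane-3-carboxylate
Product: 7 (2S,3S,4S)-2-Ar-4-hydroxy-5-oxooxolane-3-carboxylic acid, via trimethylstannyl ester 6 (not isolated)
Conditions: Me3SnOH (4 equiv), ClCH2CH2Cl, 70 °C; then 1 M HCl
Reagents that add atoms: trimethyltin hydroxide, C[Sn](C)(C)O
Why: Near-neutral tin hydroxide cleavage of the methyl ester, which should spare the aryl silyl ether and the three stereocentres.

Step 4
Reactants: 7 (2S,3S,4S)-2-Ar-4-hydroxy-5-oxooxolane-3-carboxylic acid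
Product: 8 (3S,4S,5S)-5-Ar-3-hydroxy-4-(hydroxymethyl)oxolan-2-one
Conditions: BH3·SMe2 (1.5 equiv), THF, −10 → 0 °C; MeOH quench
Reagents that add atoms: none
Why: Borane reduces a carboxylic acid much faster than a lactone (the known reduction of paraconic acids), so only C9′ is taken to the alcohol.

Step 5
Reactants: 8 (3S,4S,5S)-5-Ar-3-hydroxy-4-(hydroxymethyl)oxolan-2-one; 2 3-methoxy-4-(triisopropylsilyloxy)benzaldehyde
Product: 10 (2S,4aR,5S,7aS)-2,5-di-Ar-tetrahydro-4H-furo[3,4-d][1,3]dioxin-7(5H)-one (trans-fused 1,3-dioxane/γ-lactone), via bis(trimethylsilyl) ether 9 (not isolated)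
Conditions: iPrOSiMe3 (2.2 equiv), Me3SiOTf (5 mol%), CH2Cl2, −40 → −20 °C; pyridine quench
Reagents that add atoms: none
Why: Noyori-type acetalisation: in situ silylation of the diol and silyl-triflate-catalysed condensation with the aldehyde, driven by formation of hexamethyldisiloxane, should close the dioxane across C8–O/C9′–O at low temperature with the aryl group equatorial on the acetal carbon.

Step 6
Reactants: 10 (2S,4aR,5S,7aS)-2,5-di-Ar-tetrahydro-4H-furo[3,4-d][1,3]dioxin-7(5H)-one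
Product: 13 (3S,3aR,6R,6aR)-3,6-di-Ar-6a-hydroxytetrahydro-1H,3H-furo[3,4-c]furan-1-one, via silyl ketene acetal 11 (not isolated), via rearranged trimethylsilyl ether 12 (not isolated)
Conditions: LiN(iPr)2 (1.15 equiv), Me3SiCl, THF, −78 °C; solvent switch to CH2Cl2; Me3SiOTf (0.2 equiv), 2,6-di-tert-butyl-4-methylpyridine (0.3 equiv), −78 → −30 °C; then 1 M HCl, THF, 0 °C
Reagents that add atoms: none
Why: Proposed new method: the lactone is converted into its silyl ketene acetal 11, and catalytic silyl triflate ionises the acetal at the C7–O bond to the enol oxygen (the better leaving group, as in vinyl acetal rearrangements), giving an aryl-stabilised oxocarbenium ion on the C9′ oxygen tethered to an α-silyloxy ketene acetal whose carbon C8 adds to C7 with release of the silyl triflate. The closest known reaction types are the Lewis-acid 1,3 O→C rearrangement of cyclic vinyl acetals (4,5-dihydro-1,3-dioxepins to tetrahydrofurans, Petasis–Ferrier rearrangement), the Mukaiyama aldol addition of silyl ketene acetals to acetals and, as anionic 1,2 counterparts, the Chan and [1,2]-Wittig rearrangements. Ring B closes in a 5-(enolexo)-endo-trig mode, the same mode as in the dihydrodioxepin contraction. C8 is controlled by the C9′ tether on C8′, which can deliver C7 only to the face that gives the cis-fused bicycle; C7 is controlled by the (E)-oxocarbenium ion placing its aryl group pseudo-equatorial on the convex face, cis to the C8 oxygen. The step needs C–C closure to outrun unproductive ionisation of the other C7–O bond and protodesilylation back to 10; the reversibility of acetal ionisation, the irreversible C–C bond formation, strain release from the trans-fused dioxane and the hindered pyridine base should secure this.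

Step 7
Reactants: 13 (3S,3aR,6R,6aR)-3,6-di-Ar-6a-hydroxytetrahydro-1H,3H-furo[3,4-c]furan-1-one
Product: 14 (2R,3S,4R)-2-Ar-4-[(S)-Ar(hydroxy)methyl]-3-(hydroxymethyl)oxolan-3-ol
Conditions: LiBH4 (3 equiv), THF, 0 °C → rt; aq NH4Cl
Reagents that add atoms: none
Why: Borohydride reduction of the α-hydroxy lactone to the diol, which should leave the aryl silyl ethers and the benzylic ether of ring B untouched.

Step 8
Reactants: 14 (2R,3S,4R)-2-Ar-4-[(S)-Ar(hydroxy)methyl]-3-(hydroxymethyl)oxolan-3-ol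
Product: 16 (3R,3aS,6S,6aR)-3,6-di-Ar-tetrahydro-1H,3H-furo[3,4-c]furan-3a-ol (bis-TIPS ether of the target), via primary mesylate 15 (not isolated)
Conditions: MsCl (1.05 equiv), Et3N (3 equiv), CH2Cl2, −20 → 35 °C
Reagents that add atoms: none
Why: Selective sulfonylation of the primary C9 hydroxyl and 5-exo-tet Williamson closure by the C7′ hydroxyl, which retains the C7′ configuration from step 2 and gives ring A with the aryl group exo under non-acidic conditions that should not epimerise C7.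

Step 9
Reactants: 16 (3R,3aS,6S,6aR)-3,6-di-Ar-tetrahydro-1H,3H-furo[3,4-c]furan-3a-ol
Product: 17 8-hydroxypinoresinol
Conditions: Bu4NF (2.2 equiv), AcOH (2.2 equiv), THF, 0 °C
Reagents that add atoms: none
Why: Buffered fluoride desilylation of the two aryl silyl ethers, which avoids both acid (benzylic epimerisation) and hydrogenolysis (benzylic C–O cleavage).

**Compound list**

1 | vanillin | COc1cc(C=O)ccc1O | starting material
2 | 3-methoxy-4-(triisopropylsilyloxy)benzaldehyde | COc1cc(C=O)ccc1O[Si](C(C)C)(C(C)C)C(C)C | intermediate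
3 | dimethyl (S)-malate | COC(=O)C[C@H](O)C(=O)OC | starting material
4 | dimethyl (2S,3R)-2-hydroxy-3-[(S)-hydroxy(Ar)methyl]butanedioate (open-chain aldol adduct) | COC(=O)[C@@H](O)[C@H](C(=O)OC)[C@H](O)c1ccc(O[Si](C(C)C)(C(C)C)C(C)C)c(OC)c1 | intermediate
5 | methyl (2S,3S,4S)-2-Ar-4-hydroxy-5-oxooxolane-3-carboxylate | O=C1O[C@H](c2ccc(O[Si](C(C)C)(C(C)C)C(C)C)c(OC)c2)[C@@H](C(=O)OC)[C@@H]1O | intermediate
6 | trimethylstannyl ester of acid 7 | O=C1O[C@H](c2ccc(O[Si](C(C)C)(C(C)C)C(C)C)c(OC)c2)[C@@H](C(=O)O[Sn](C)(C)C)[C@@H]1O | intermediate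
7 | (2S,3S,4S)-2-Ar-4-hydroxy-5-oxooxolane-3-carboxylic acid | O=C1O[C@H](c2ccc(O[Si](C(C)C)(C(C)C)C(C)C)c(OC)c2)[C@@H](C(=O)O)[C@@H]1O | intermediate
8 | (3S,4S,5S)-5-Ar-3-hydroxy-4-(hydroxymethyl)oxolan-2-one | O=C1O[C@H](c2ccc(O[Si](C(C)C)(C(C)C)C(C)C)c(OC)c2)[C@@H](CO)[C@@H]1O | intermediate
9 | bis(trimethylsilyl) ether of diol 8 | O=C1O[C@H](c2ccc(O[Si](C(C)C)(C(C)C)C(C)C)c(OC)c2)[C@@H](CO[Si](C)(C)C)[C@@H]1O[Si](C)(C)C | intermediate
10 | (2S,4aR,5S,7aS)-2,5-di-Ar-tetrahydro-4H-furo[3,4-d][1,3]dioxin-7(5H)-one (trans-fused acetal of 8 with 2) | O=C1O[C@H](c2ccc(O[Si](C(C)C)(C(C)C)C(C)C)c(OC)c2)[C@H]3CO[C@H](c4ccc(O[Si](C(C)C)(C(C)C)C(C)C)c(OC)c4)O[C@H]13 | intermediate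
11 | trimethylsilyl ketene acetal of 10 (2,5-di-Ar-7-trimethylsilyloxy-4a,5-dihydro-4H-furo[3,4-d][1,3]dioxine) | C[Si](C)(C)OC1=C2O[C@@H](c3ccc(O[Si](C(C)C)(C(C)C)C(C)C)c(OC)c3)OC[C@@H]2[C@@H](c4ccc(O[Si](C(C)C)(C(C)C)C(C)C)c(OC)c4)O1 | intermediate
12 | O-trimethylsilyl ether of 13 | COc1cc([C@H]2OC(=O)[C@]3(O[Si](C)(C)C)[C@@H](c4ccc(O[Si](C(C)C)(C(C)C)C(C)C)c(OC)c4)OC[C@H]23)ccc1O[Si](C(C)C)(C(C)C)C(C)C | intermediate
13 | (3S,3aR,6R,6aR)-3,6-di-Ar-6a-hydroxytetrahydro-1H,3H-furo[3,4-c]furan-1-one | COc1cc([C@H]2OC(=O)[C@]3(O)[C@@H](c4ccc(O[Si](C(C)C)(C(C)C)C(C)C)c(OC)c4)OC[C@H]23)ccc1O[Si](C(C)C)(C(C)C)C(C)C | intermediate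
14 | (2R,3S,4R)-2-Ar-4-[(S)-Ar(hydroxy)methyl]-3-(hydroxymethyl)oxolan-3-ol | OC[C@]1(O)[C@@H](c2ccc(O[Si](C(C)C)(C(C)C)C(C)C)c(OC)c2)OC[C@@H]1[C@H](O)c3ccc(O[Si](C(C)C)(C(C)C)C(C)C)c(OC)c3 | intermediate
15 | primary methanesulfonate of triol 14 | CS(=O)(=O)OC[C@]1(O)[C@@H](c2ccc(O[Si](C(C)C)(C(C)C)C(C)C)c(OC)c2)OC[C@@H]1[C@H](O)c3ccc(O[Si](C(C)C)(C(C)C)C(C)C)c(OC)c3 | intermediate
16 | (3R,3aS,6S,6aR)-3,6-di-Ar-tetrahydro-1H,3H-furo[3,4-c]furan-3a-ol (bis-TIPS ether of the target) | COc1cc([C@H]2OC[C@]3(O)[C@@H](c4ccc(O[Si](C(C)C)(C(C)C)C(C)C)c(OC)c4)OC[C@H]23)ccc1O[Si](C(C)C)(C(C)C)C(C)C | intermediate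
17 | 8-hydroxypinoresinol, (3R,3aS,6S,6aR)-3,6-bis(4-hydroxy-3-methoxyphenyl)tetrahydro-1H,3H-furo[3,4-c]furan-3a-ol | COc1cc([C@H]2OC[C@]3(O)[C@@H](c4ccc(O)c(OC)c4)OC[C@H]23)ccc1O | target

**Step count.** Total: 9 steps. Longest linear sequence: 9 steps (1 → 2 → 5 → 7 → 8 → 10 → 13 → 14 → 16 → 17); aldehyde 2 is used a second time in step 5.

**Steps most likely to fail**

Step 6 (Proposed new method). The acetal may ionise only at the other C7–O bond, the ketene acetal may be protonated back to 10, or closure may place the aryl group endo. The fallback reaches the same oxocarbenium/ketene acetal pair from an open-chain mixed acetal and closes it by a known intramolecular Mukaiyama-type acetal aldol; it closes ring B directly, so the ring contraction is given up. It sets out from diol 8. Exhaustive silylation (Et3SiOTf, 2,6-lutidine) gives the bis(triethylsilyl) ether F1. The primary silyl group is removed selectively (PPTS, MeOH/CH2Cl2, 0 °C) to give the primary alcohol F2. Acid-catalysed exchange (PPTS, CH2Cl2, molecular sieves) with the dimethyl acetal F3 of aldehyde 2 (from 2 with HC(OMe)3, cat. TsOH, MeOH) gives the mixed methyl acetal F4; either epimer at the acetal carbon serves. LiN(iPr)2/Me3SiCl then gives the silyl ketene acetal F5. Catalytic Me3SiOTf expels the methoxy group and C8 closes on the tethered oxocarbenium ion, with cis fusion enforced by the tether, to the triethylsilyl ether F6. Hydrolysis (1 M HCl, THF) brings the route back at 13.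

Step 5. Ring closure to the trans-fused dioxane may be slow, so that the primary hydroxyl instead attacks the lactone (translactonisation) or open-chain acetals accumulate. The fallback inverts C8 first, so that a strain-free cis-fused acetal forms; C8 becomes trigonal in step 6 anyway. It sets out from 5. Mitsunobu inversion (PPh3, DIAD, 4-nitrobenzoic acid, THF) gives the inverted 4-nitrobenzoate F7. Me3SnOH cleaves both ester groups through the stannyl ester F8 and gives, after HCl work-up, the cis-hydroxy acid F9. BH3·SMe2 gives the cis-diol F10. Condensation with 2 (PPTS, benzene, reflux with water removal) gives the cis-fused acetal F11. Under the conditions of step 6, F11 gives the ketene acetal F12, which ionises to the same oxocarbenium ion as 11 and returns to the route at 13 (through 12).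

Step 2. Facial selectivity at the carbinol carbon C7′ may be poor, giving the lactone as a mixture of C7′ epimers. The fallback moves control of C7′ from the kinetic aldol to a thermodynamic equilibration. It sets out from the crude lactonisation product of 4, which contains 5 and its C7′ epimer, the 2,3-cis lactone F13. Treatment with CF3CO2H (or BF3·OEt2) in CH2Cl2 reversibly ionises the benzylic lactone C–O bond of the electron-rich aryl group. The mixture should funnel into the more stable all-trans lactone, and the route is rejoined at 5.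

**Further compounds**

F1 | step 6 | bis(triethylsilyl) ether of diol 8 | O=C1O[C@H](c2ccc(O[Si](C(C)C)(C(C)C)C(C)C)c(OC)c2)[C@@H](CO[Si](CC)(CC)CC)[C@@H]1O[Si](CC)(CC)CC
F2 | step 6 | 5-Ar-4-(hydroxymethyl)-3-(triethylsilyloxy)oxolan-2-one (secondary silyl ether of 8) | O=C1O[C@H](c2ccc(O[Si](C(C)C)(C(C)C)C(C)C)c(OC)c2)[C@@H](CO)[C@@H]1O[Si](CC)(CC)CC
F3 | step 6 | 3-methoxy-4-(triisopropylsilyloxy)benzaldehyde dimethyl acetal | COC(OC)c1ccc(O[Si](C(C)C)(C(C)C)C(C)C)c(OC)c1
F4 | step 6 | mixed methyl acetal of F2 with aldehyde 2 (both epimers at the acetal carbon) | O=C1O[C@H](c2ccc(O[Si](C(C)C)(C(C)C)C(C)C)c(OC)c2)[C@@H](COC(OC)c3ccc(O[Si](C(C)C)(C(C)C)C(C)C)c(OC)c3)[C@@H]1O[Si](CC)(CC)CC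
F5 | step 6 | trimethylsilyl ketene acetal of F4 | C[Si](C)(C)OC1=C(O[Si](CC)(CC)CC)[C@H](COC(OC)c2ccc(O[Si](C(C)C)(C(C)C)C(C)C)c(OC)c2)[C@@H](c3ccc(O[Si](C(C)C)(C(C)C)C(C)C)c(OC)c3)O1
F6 | step 6 | O-triethylsilyl ether of 13 | COc1cc([C@H]2OC(=O)[C@]3(O[Si](CC)(CC)CC)[C@@H](c4ccc(O[Si](C(C)C)(C(C)C)C(C)C)c(OC)c4)OC[C@H]23)ccc1O[Si](C(C)C)(C(C)C)C(C)C
F7 | step 5 | C4-inverted 4-nitrobenzoate of lactone ester 5 | O=C1O[C@H](c2ccc(O[Si](C(C)C)(C(C)C)C(C)C)c(OC)c2)[C@@H](C(=O)OC)[C@H]1OC(=O)c3ccc(cc3)[N+](=O)[O-]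
F8 | step 5 | trimethylstannyl ester of acid F9 | O=C1O[C@H](c2ccc(O[Si](C(C)C)(C(C)C)C(C)C)c(OC)c2)[C@@H](C(=O)O[Sn](C)(C)C)[C@H]1O
F9 | step 5 | C4 epimer of acid 7 (hydroxyl cis to the carboxyl group) | O=C1O[C@H](c2ccc(O[Si](C(C)C)(C(C)C)C(C)C)c(OC)c2)[C@@H](C(=O)O)[C@H]1O
F10 | step 5 | C3 epimer of diol 8 (hydroxyl cis to the hydroxymethyl group) | O=C1O[C@H](c2ccc(O[Si](C(C)C)(C(C)C)C(C)C)c(OC)c2)[C@@H](CO)[C@H]1O
F11 | step 5 | cis-fused acetal of F10 with 2 (aryl equatorial on the acetal carbon) | O=C1O[C@H](c2ccc(O[Si](C(C)C)(C(C)C)C(C)C)c(OC)c2)[C@H]3CO[C@@H](c4ccc(O[Si](C(C)C)(C(C)C)C(C)C)c(OC)c4)O[C@@H]13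
F12 | step 5 | trimethylsilyl ketene acetal of F11 (epimer of 11 at the acetal carbon) | C[Si](C)(C)OC1=C2O[C@H](c3ccc(O[Si](C(C)C)(C(C)C)C(C)C)c(OC)c3)OC[C@@H]2[C@@H](c4ccc(O[Si](C(C)C)(C(C)C)C(C)C)c(OC)c4)O1
F13 | step 2 | C2 epimer of lactone ester 5 (aryl cis to the ester group) | O=C1O[C@@H](c2ccc(O[Si](C(C)C)(C(C)C)C(C)C)c(OC)c2)[C@@H](C(=O)OC)[C@@H]1O
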